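Follow the dissolved reagent through these flasks: each adduct step consumes it, and transfer from the gas renews it.

| flask | substrate | gas | time |
|---|---|---|---|
| summer | 6.0 mM | 8.8 mM (held) | 6.0 min |
| spring | 8.0 mM | 8.8 mM (held) | 6.0 min |
| autumn | 12 mM | 8.8 mM (held) | 6.0 min |
| dawn | 20 mM | 8.8 mM (held) | 6.0 min |
| dusk | 30 mM | 8.8 mM (held) | 6.0 min |

    substrate + reagent → first product + by-product (k1 = 0.99 /M/s)
    reagent + first product → bis adduct + by-product (k2 = 1.6 /M/s)
    reagent + bis adduct → tris adduct + by-product (k3 = 0.45 /M/s)
    reagent + tris adduct → tetra adduct + by-product (k4 = 0.034 /M/s)
    gas ⇌ reagent, rate k5*(csat - [reagent]) (k5 = 0.024 /s, csat = 8.8 mM)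

* [tetra adduct] at the end for summer, spring, autumn, dawn, dusk, in this order
* how that number moves from the first to the last of them (falls, then rises / rises all the way / rises, then falls / hardly changes / falls all the way)

- at the start none of reagent is dissolved
- "hardly changes" means that all values lie within two and a half points (for a concentration: within two and a half percent of the largest)
- run time (summer): 6.0 min

Divide the transfer coefficient by the first rate constant: 24.2 mM. This is the balance charge, the substrate concentration at which the pseudo-first-order constant of the first step for reagent equals the transfer coefficient. First product takes up reagent with a constant of similar size, 1.6 /M/s against 0.99 /M/s, so I expect the total uptake of reagent to stay near that of the first step at the charge as substrate turns over. I then reckon the reagent on a plateau: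

plateau = csat / (1 + charge / balance charge)

For summer that gives 7.05 mM. At a fixed plateau the steps are pseudo-first-order, and their clock is the exposure, plateau times time. Suppose the tetra adduct grows as charge × exposure^n. The row then turns where

turning charge = balance charge / (n − 1)

Solve both ends. If the chain is still early, tetra adduct needs 4 reagent additions in a row, so n = 4 and the row turns at 8.08 mM. If the chain has already reached tris adduct, the last step acts by itself, n = 1, and the row keeps rising.

The real flasks lie between these ends. The third rate constant times exposure is 1.14 in summer and 0.637 in dusk, so that step is neither early nor finished. For the last step in summer the product is 0.0863, below 1. Even n = 2 puts the turn at 24.2 mM, below the dusk charge, and the early end puts it above the summer charge. Scoring each shape by where the turning charge stands against the range of charges, I commit to this: rises, then falls, with the turn above 8.08 mM; my reckoning gives no row of values.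

The forecast gives 0.05 mM, 0.056 mM, 0.061 mM, 0.057 mM and 0.048 mM, so rises, then falls, arguing that “the larger substrate pool wins at first until the steep loss of conversion per molecule overtakes it”.

The simulation gives 0.0509 mM, 0.0576 mM, 0.0628 mM, 0.0573 mM and 0.0439 mM: rises, then falls, with the row turning at 13 mM. Read at that turn, the balance charge gives n = 2.89. In dusk the plateau reckons 3.93 mM, and the reagent at 3.00 min stands at 3.77 mM.

The constants used here belong to no real substance.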